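**Retrosynthetic overview**
- **Feature.** Tetralin numbering: C1 carries the aryl group, C2 the sulfated arm C2a, C3 the hydroxymethyl arm C3a, and C4 is the benzylic CH2. Ring A is aromatic and ring B saturated. The syringyl ring on C1 and C2a on C2 are trans vicinal carbon substituents on the bond next to ring A. They mark the two ends of a former ring-A-conjugated C1=C2 double bond.
- **Late disconnections.** These are O–SO3H at C2a, the three O-benzyl groups, and C2a–O back to C2a–B(pin). The boron keeps C2a distinct from the benzylated C3a.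
- **Key disconnection.** C2–C2a and C1–aryl are cut together. This gives the (3S)-dihydronaphthalene, iodomethyl pinacol boronate and O-benzyl-4-bromosyringol, which nickel joins in one operation.
- **Ring order.** Both aromatic rings are bought. Ring B is the only ring made. It closes at C1–C8a by Friedel–Crafts acylation of an (S)-benzylsuccinic half-ester and is then taken to the alkene by reduction, C3a benzylation and dehydration.
- **Stereochemistry.** C3 comes from rhodium-catalysed asymmetric hydrogenation of the Stobbe half-ester. In the key step C3 directs C2 and C2 directs C1.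

Key step: step 9

**Remarks**
- **Numbering.** The tetralin numbering above is used for every bicyclic compound, so ring A carries H at C5, OMe at C6 and C8, and the protected oxygen at C7. The systematic 1,2-dihydronaphthalene name of the key alkene reads 6-benzyloxy-5,7-dimethoxy and describes the same compound.
- **Order of events.** Ring B is closed while C3a is still the methyl ester. A free or benzylated C3a oxygen would trap the activated C1 acyl group as a five-membered lactone.
- **Assumption on step 3.** The facial sense is assigned by the quadrant model that links bisphospholane–rhodium catalysts on enamides and on itaconates. If a test run gives the (R)-acid, the (S,S)-ligand is used instead.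
- **Assumption on the target form.** The target is taken as the hydrogen sulfate drawn. The sulfate is carried as its sodium salt and protonated only at the end.

**Step 1**
Reactants: 1 syringaldehyde
Product: 2 4-(benzyloxy)-3,5-dimethoxybenzaldehyde
Conditions: BnBr (1.1 equiv), K2CO3 (1.5 equiv), DMF, 60 °C
Reagents that add atoms: benzyl bromide, BrCc1ccccc1
Why: Williamson ether synthesis on the acidic phenoxide, in which the non-enolisable aldehyde is a spectator.

**Step 2**
Reactants: 2 4-(benzyloxy)-3,5-dimethoxybenzaldehyde; 3 dimethyl succinate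
Product: 5 (E)-4-[4-(benzyloxy)-3,5-dimethoxyphenyl]-3-(methoxycarbonyl)but-3-enoic acid, via paraconic ester lactone 4 (not isolated)
Conditions: NaOMe (1.5 equiv), MeOH, reflux; then aq HCl
Reagents that add atoms: none
Why: Stobbe condensation, in which the succinate enolate adds to the aldehyde, the aldolate lactonises to 4, and base-induced ring opening gives the half-ester carboxylate with the aryl group trans to the ester (E) for steric reasons.

**Step 3**
Reactants: 5 (E)-half-ester
Product: 6 (3S)-4-[4-(benzyloxy)-3,5-dimethoxyphenyl]-3-(methoxycarbonyl)butanoic acid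
Conditions: [Rh(cod)2]BF4 (1 mol%), (R,R)-Et-DuPhos (1.1 mol%), NaOMe (10 mol%), H2 (6 bar), MeOH, rt; dilute HCl work-up
Reagents that add atoms: none
Why: Rhodium-catalysed asymmetric hydrogenation of a Stobbe-type itaconate half-ester, an established substrate class in which the carboxylate arm chelates rhodium and the C2-symmetric bisphospholane shields one alkene face, setting the future C3 as (S) while the homogeneous catalyst leaves the benzyl ether alone.

**Step 4**
Reactants: 6 (3S)-half-ester
Product: 8 methyl (3S)-7-(benzyloxy)-6,8-dimethoxy-1-oxotetralin-3-carboxylate, via mixed trifluoroacetic anhydride 7 (not isolated)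
Conditions: (CF3CO)2O (2.5 equiv), CH2Cl2, 0 °C to rt
Reagents that add atoms: trifluoroacetic anhydride, O=C(OC(=O)C(F)(F)F)C(F)(F)F (its acyl group sits in 7 only and leaves again on ring closure)
Why: Intramolecular Friedel–Crafts acylation through the mixed anhydride, in which the attacked carbon (future C8a) has one ortho and one para methoxy group, the two ortho positions are equivalent, six-ring closure is preferred over an indanone, and the metal-free medium spares the benzyl ether, the peri methoxy group and C3.

**Step 5**
Reactants: 8 tetralone ester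
Product: 9 (3S)-7-(benzyloxy)-3-(hydroxymethyl)-6,8-dimethoxytetralin-1-ol (C1 epimers)
Conditions: LiAlH4 (2 equiv), THF, 0 °C to rt; H2O/aq NaOH work-up
Reagents that add atoms: none
Why: Hydride reduction of ketone and ester in one operation, in which the C1 carbinol configuration does not matter because step 7 erases it and reduction outruns enolisation at C3.

**Step 6**
Reactants: 9 diol
Product: 10 (3S)-7-(benzyloxy)-3-[(benzyloxy)methyl]-6,8-dimethoxytetralin-1-ol (C1 epimers)
Conditions: NaH (1.05 equiv), BnBr (1.05 equiv), Bu4NI (5 mol%), THF, 0 °C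
Reagents that add atoms: benzyl bromide, BrCc1ccccc1
Why: Williamson ether synthesis with one equivalent of electrophile, which should go to the unhindered primary C3a alkoxide because the secondary C1 alkoxide is crowded by the peri C8 methoxy group.

**Step 7**
Reactants: 10 mono-benzyl ether
Product: 11 (3S)-7-(benzyloxy)-3-[(benzyloxy)methyl]-6,8-dimethoxy-3,4-dihydronaphthalene (C1=C2)
Conditions: p-TsOH·H2O (2 mol%), 4 Å sieves, toluene, 60 °C, argon
Reagents that add atoms: none
Why: Acid-catalysed E1 dehydration, in which the C1 cation is stabilised by the C6 and C8 methoxy groups so a trace of acid suffices, and loss of a C2 proton is the only elimination open, giving the ring-A-conjugated alkene with C3 untouched.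

**Step 8**
Reactants: 12 4-bromo-2,6-dimethoxyphenol
Product: 13 2-(benzyloxy)-5-bromo-1,3-dimethoxybenzene
Conditions: BnBr (1.1 equiv), K2CO3 (1.5 equiv), DMF, 60 °C
Reagents that add atoms: benzyl bromide, BrCc1ccccc1
Why: Williamson ether synthesis on the phenoxide, with the aryl bromide inert under these conditions.

**Step 9**
Reactants: 11 (3S)-dihydronaphthalene; 13 2-(benzyloxy)-5-bromo-1,3-dimethoxybenzene; 14 2-(iodomethyl)-4,4,5,5-tetramethyl-1,3,2-dioxaborolane
Product: 15 (1R,2S,3S)-7-(benzyloxy)-1-[4-(benzyloxy)-3,5-dimethoxyphenyl]-3-[(benzyloxy)methyl]-6,8-dimethoxy-2-[(pinacolboryl)methyl]tetralin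
Conditions: NiBr2(dme) (10 mol%), 4,4'-di-tert-butyl-2,2'-bipyridine (12 mol%), Mn powder (4 equiv), Me3SiCl (5 mol%), DMA (0.5 M in 11), 25–30 °C; 13 and 14 (2.5 equiv each) added slowly by syringe pump
Reagents that add atoms: none
Why: Proposed new method: zerovalent nickel formed from NiBr2(dme), the bipyridine and Mn inserts into the C–Br bond of 13, while a monovalent nickel species abstracts iodine from 14 to release the borylmethyl radical, whose vacant boron orbital makes it mildly electrophilic and so matched to the electron-rich alkene of 11. Both alkene carbons carry one hydrogen, so regiochemistry rests on radical stability alone: attack at C2 (C2–C2a bond) leaves a C1 radical conjugated with ring A and its C6 and C8 methoxy groups, whereas attack at C1 would leave an unstabilised secondary radical. The C1 radical is trapped by the divalent aryl nickel bromide, the trivalent aryl(benzyl)nickel species reductively eliminates to form the C1–aryl bond, and Mn returns nickel to its low-valent state; no ring is closed. C2 is set by substrate control, the radical entering the half-chair face opposite the C3 benzyloxymethyl arm, and C1 is set by the new C2 arm, because radical capture at nickel is reversible and the less crowded trans diastereomer should eliminate faster. The closest known reaction types are nickel-catalysed three-component alkylarylation of vinylarenes with alkyl and aryl halides and nickel-catalysed reductive arylation of alpha-halo boronic esters, neither shown on a cyclic 1,2-disubstituted trialkoxy styrene. The step needs addition to the alkene to outrun direct aryl–CH2B(pin) coupling, which is favoured by a high concentration of 11, a modest nickel loading and slow addition of the two cheap partners in excess.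

**Step 10**
Reactants: 15 boronic ester
Product: 16 (1R,2S,3S)-7-(benzyloxy)-1-[4-(benzyloxy)-3,5-dimethoxyphenyl]-3-[(benzyloxy)methyl]-2-(hydroxymethyl)-6,8-dimethoxytetralin
Conditions: NaBO3·4H2O (5 equiv), THF/H2O 1:1, rt
Reagents that add atoms: sodium perborate, [Na+].[O-]OB=O
Why: Boronic ester oxidation by peroxide addition to boron and 1,2-migration of C2a from boron to oxygen, which touches no stereocentre and is mild enough for the electron-rich arenes and the benzyl ethers.

**Step 11**
Reactants: 16 C2a alcohol
Product: 17 sodium [(1R,2S,3S)-7-(benzyloxy)-1-[4-(benzyloxy)-3,5-dimethoxyphenyl]-3-[(benzyloxy)methyl]-6,8-dimethoxytetralin-2-yl]methyl sulfate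
Conditions: SO3·pyridine (5 equiv), pyridine, rt to 40 °C; then aq NaHCO3; SiO2 (CH2Cl2/MeOH)
Reagents that add atoms: sulfur trioxide–pyridine complex, O=S(=O)([O-])[n+]1ccccc1; sodium hydrogencarbonate, [Na+].OC([O-])=O
Why: O-sulfation with the sulfur trioxide–pyridine complex at the only free hydroxyl group, so no site selectivity is needed, and exchange to the sodium salt removes pyridine, which would slow the later hydrogenolysis.

**Step 12**
Reactants: 17 protected sodium sulfate
Product: 19 CNP0111670.1, [(1R,2S,3S)-7-hydroxy-1-(4-hydroxy-3,5-dimethoxyphenyl)-3-(hydroxymethyl)-6,8-dimethoxytetralin-2-yl]methyl hydrogen sulfate, via debenzylated sodium sulfate 18 (not isolated)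
Conditions: H2 (1 atm), Pd/C (10 wt%), MeOH/H2O, rt; filter; aq HCl (1.0 equiv), 0 °C; C18 desalting (H2O then MeOH/H2O); lyophilise
Reagents that add atoms: none
Why: Catalytic hydrogenolysis of two aryl benzyl ethers and one alkyl benzyl ether under neutral conditions that alkyl sulfate salts tolerate, followed by cold protonation and reversed-phase desalting, with the C1 diarylmethine bonds inert to Pd/C at ambient pressure.

**Compound list**
1 | syringaldehyde | COc1cc(C=O)cc(OC)c1O | starting material
2 | 4-(benzyloxy)-3,5-dimethoxybenzaldehyde | COc1cc(C=O)cc(OC)c1OCc1ccccc1 | intermediate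
3 | dimethyl succinate | COC(=O)CCC(=O)OC | starting material
4 | methyl 2-[4-(benzyloxy)-3,5-dimethoxyphenyl]-5-oxotetrahydrofuran-3-carboxylate (racemic diastereomer mixture) | COC(=O)C1CC(=O)OC1c1cc(OC)c(OCc2ccccc2)c(OC)c1 | intermediate
5 | (E)-4-[4-(benzyloxy)-3,5-dimethoxyphenyl]-3-(methoxycarbonyl)but-3-enoic acid | COC(=O)/C(CC(=O)O)=C/c1cc(OC)c(OCc2ccccc2)c(OC)c1 | intermediate
6 | (3S)-4-[4-(benzyloxy)-3,5-dimethoxyphenyl]-3-(methoxycarbonyl)butanoic acid | COC(=O)[C@H](CC(=O)O)Cc1cc(OC)c(OCc2ccccc2)c(OC)c1 | intermediate
7 | mixed anhydride of 6 and trifluoroacetic acid | COC(=O)[C@H](CC(=O)OC(=O)C(F)(F)F)Cc1cc(OC)c(OCc2ccccc2)c(OC)c1 | intermediate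
8 | methyl (3S)-7-(benzyloxy)-6,8-dimethoxy-1-oxotetralin-3-carboxylate | COC(=O)[C@@H]1CC(=O)c2c(OC)c(OCc3ccccc3)c(OC)cc2C1 | intermediate
9 | (3S)-7-(benzyloxy)-3-(hydroxymethyl)-6,8-dimethoxytetralin-1-ol (C1 epimers) | OC[C@@H]1CC(O)c2c(OC)c(OCc3ccccc3)c(OC)cc2C1 | intermediate
10 | (3S)-7-(benzyloxy)-3-[(benzyloxy)methyl]-6,8-dimethoxytetralin-1-ol (C1 epimers) | OC1C[C@@H](COCc2ccccc2)Cc2cc(OC)c(OCc3ccccc3)c(OC)c12 | intermediate
11 | (3S)-7-(benzyloxy)-3-[(benzyloxy)methyl]-6,8-dimethoxy-3,4-dihydronaphthalene (C1=C2) | C1=C[C@@H](COCc2ccccc2)Cc2cc(OC)c(OCc3ccccc3)c(OC)c12 | intermediate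
12 | 4-bromo-2,6-dimethoxyphenol | COc1cc(Br)cc(OC)c1O | starting material
13 | 2-(benzyloxy)-5-bromo-1,3-dimethoxybenzene | COc1cc(Br)cc(OC)c1OCc1ccccc1 | intermediate
14 | 2-(iodomethyl)-4,4,5,5-tetramethyl-1,3,2-dioxaborolane | CC1(C)OB(CI)OC1(C)C | starting material
15 | (1R,2S,3S)-1-aryl-2-[(pinacolboryl)methyl]-3-[(benzyloxy)methyl]tetralin, tri-O-benzyl | COc1cc([C@@H]2c3c(cc(OC)c(OCc4ccccc4)c3OC)C[C@H](COCc3ccccc3)[C@H]2CB2OC(C)(C)C(C)(C)O2)cc(OC)c1OCc1ccccc1 | intermediate
16 | (1R,2S,3S)-C2a alcohol, tri-O-benzyl | COc1cc([C@@H]2c3c(cc(OC)c(OCc4ccccc4)c3OC)C[C@H](COCc3ccccc3)[C@H]2CO)cc(OC)c1OCc1ccccc1 | intermediate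
17 | (1R,2S,3S)-C2a sodium sulfate, tri-O-benzyl | COc1cc([C@@H]2c3c(cc(OC)c(OCc4ccccc4)c3OC)C[C@H](COCc3ccccc3)[C@H]2COS(=O)(=O)[O-])cc(OC)c1OCc1ccccc1.[Na+] | intermediate
18 | sodium salt of the target | COc1cc([C@@H]2c3c(cc(OC)c(O)c3OC)C[C@H](CO)[C@H]2COS(=O)(=O)[O-])cc(OC)c1O.[Na+] | intermediate
19 | CNP0111670.1, (1R,2S,3S)-hydrogen sulfate | COc1cc([C@@H]2c3c(cc(OC)c(O)c3OC)C[C@H](CO)[C@H]2COS(=O)(=O)O)cc(OC)c1O | target

**Step count:** 12 steps in total. The longest linear sequence is 11 steps (steps 1–7 and 9–12). Step 8 is a one-step branch.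

**Steps most likely to fail**

**1. Step 9.**
- **What may go wrong.** The borylmethyl radical may be captured by the aryl nickel species before it adds to the hindered internal alkene. The benzylic nickel species may lose a C2 hydrogen. The facial bias at C2 may be weak.
- **Fallback (known chemistry).** It sets out from 6, uses 2, and returns at 16. The potassium salt of 6 is reduced at the ester with Ca(BH4)2 (CaCl2/NaBH4, EtOH). Acidification then closes (S)-4-[4-(benzyloxy)-3,5-dimethoxybenzyl]dihydrofuran-2(3H)-one F1.
- The lithium enolate of F1 (LiN(iPr)2, THF, −78 °C) adds to aldehyde 2 anti to the benzyl arm. This gives the (3R,4S)-trans hydroxybenzyl lactone F2 as carbinol epimers.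
- CF3CO2H in CH2Cl2 ionises the carbinol. Ring A then closes onto the cation by Friedel–Crafts alkylation (C1–C8a) to give the trans,trans aryltetralin lactone F3.
- KOH and BnBr in refluxing toluene open the lactone, with O-benzylation at C3a and esterification at C2a, to give the benzyl ester benzyl ether F4.
- LiAlH4 in THF reduces the ester to 16.

**2. Step 12.**
- **What may go wrong.** Hydrogenolysis of the anionic, amphiphilic substrate may be slow or incomplete. The sulfate ester may be partly solvolysed during handling.
- **Fallback.** It sets out from 16 and returns at 19, carrying the sulfate as a neutral masked diester. Alcohol 16 is treated with 2,2,2-trichloroethoxysulfonyl-1,2-dimethylimidazolium triflate and 1,2-dimethylimidazole in CH2Cl2. This gives the 2,2,2-trichloroethyl sulfate diester F5, which can be purified on silica.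
- Pd/C with HCO2NH4 in MeOH removes the three benzyl groups and the trichloroethyl group together, giving the ammonium salt of the target F6.
- Cold aqueous HCl and reversed-phase desalting give 19.

**3. Step 6.**
- **What may go wrong.** The primary C3a and secondary C1 hydroxyl groups may not be discriminated well enough.
- **Fallback.** It sets out from 8 and returns at 11, so that the two hydroxyl groups never coexist. NaBH4 in MeOH at 0 °C reduces only the ketone to the hydroxy ester F7.
- Catalytic p-TsOH in toluene dehydrates F7 to the methyl (3S)-dihydronaphthalene-3-carboxylate F8.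
- iBu2AlH in CH2Cl2 at −78 °C, a non-basic hydride that should not enolise the allylic ester, gives the homoallylic alcohol F9.
- NaH and BnBr in THF give 11.

**Further compounds**
F1 | step 9 | (S)-4-[4-(benzyloxy)-3,5-dimethoxybenzyl]dihydrofuran-2(3H)-one | O=C1C[C@H](Cc2cc(OC)c(OCc3ccccc3)c(OC)c2)CO1
F2 | step 9 | (3R,4S)-4-[4-(benzyloxy)-3,5-dimethoxybenzyl]-3-{[4-(benzyloxy)-3,5-dimethoxyphenyl](hydroxy)methyl}dihydrofuran-2(3H)-one (carbinol epimers) | O=C1[C@@H](C(O)c2cc(OC)c(OCc3ccccc3)c(OC)c2)[C@H](Cc2cc(OC)c(OCc3ccccc3)c(OC)c2)CO1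
F3 | step 9 | (1R,2S,3S)-aryltetralin C2a,C3a-lactone, di-O-benzyl | O=C1OC[C@H]2Cc3cc(OC)c(OCc4ccccc4)c(OC)c3[C@@H](c3cc(OC)c(OCc4ccccc4)c(OC)c3)[C@H]12
F4 | step 9 | benzyl (1R,2S,3S)-7-(benzyloxy)-1-[4-(benzyloxy)-3,5-dimethoxyphenyl]-3-[(benzyloxy)methyl]-6,8-dimethoxytetralin-2-carboxylate | O=C(OCc1ccccc1)[C@H]1[C@H](c2cc(OC)c(OCc3ccccc3)c(OC)c2)c2c(OC)c(OCc3ccccc3)c(OC)cc2C[C@@H]1COCc1ccccc1
F5 | step 12 | (1R,2S,3S)-C2a 2,2,2-trichloroethyl sulfate diester, tri-O-benzyl | COc1cc([C@@H]2c3c(cc(OC)c(OCc4ccccc4)c3OC)C[C@H](COCc3ccccc3)[C@H]2COS(=O)(=O)OCC(Cl)(Cl)Cl)cc(OC)c1OCc1ccccc1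
F6 | step 12 | ammonium salt of the target | COc1cc([C@@H]2c3c(cc(OC)c(O)c3OC)C[C@H](CO)[C@H]2COS(=O)(=O)[O-])cc(OC)c1O.[NH4+]
F7 | step 6 | methyl (3S)-7-(benzyloxy)-1-hydroxy-6,8-dimethoxytetralin-3-carboxylate (C1 epimers) | COC(=O)[C@@H]1CC(O)c2c(OC)c(OCc3ccccc3)c(OC)cc2C1
F8 | step 6 | methyl (3S)-7-(benzyloxy)-6,8-dimethoxy-3,4-dihydronaphthalene-3-carboxylate (C1=C2) | COC(=O)[C@@H]1C=Cc2c(OC)c(OCc3ccccc3)c(OC)cc2C1
F9 | step 6 | [(3S)-7-(benzyloxy)-6,8-dimethoxy-3,4-dihydronaphthalen-3-yl]methanol (C1=C2) | OC[C@@H]1C=Cc2c(OC)c(OCc3ccccc3)c(OC)cc2C1
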